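The readings stem from a simulated flask on assumed constants; noise was put on by code.

**Your hunch.** If the partner goes in at 1.80 equiv and each flask gets 5.0 h, your hunch that the hottest flask, Saturday's at 105 °C, simply wins is one I doubt, and my quick number below shows where that doubt comes from.

| setting | green | grey | violet | Tuesday's | Sunday's | Saturday's |
|---|---|---|---|---|---|---|
| substrate | 12 mM | 19 mM | 25 mM | 25 mM | 25 mM | 25 mM |
| partner | 1.8 equiv | 1.8 equiv | 3.6 equiv | 1.80 equiv | 1.80 equiv | 1.80 equiv |
| temperature | 68 °C | 95 °C | 68 °C | 55 °C | 80 °C | 105 °C |
| remark | run made earlier | run made earlier | run made earlier |  |  |  |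
| time |  |  |  | 5.0 h | 5.0 h | 5.0 h |

- green (time / h: tris adduct / %): 0.333: 0; 1.00: 1; 1.50: 0; 2.50: 3
- grey (time / min: tris adduct / %): 3.00: 1; 8.00: 1; 15.0: 0; 40.0: 9
- violet (time / h: tris adduct / %): 0.333: 0; 1.00: 10; 1.50: 15; 2.50: 30

(scatter of a reading: 1.5 percentage points)

* which flask leads in amount of tris adduct, in percent of the substrate charged ("all alike" within 1.5 percentage points) (Tuesday's / Sunday's / Saturday's / all alike)
* how much tris adduct is there at the end, in percent of the substrate charged: Tuesday's
* how much tris adduct is there at the end, in percent of the substrate charged: Sunday's
* how much tris adduct is there at the end, in percent of the substrate charged: Saturday's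

- the numbers in the tables scatter by 1.5 percentage points (one standard deviation)
- steps under discussion: substrate + partner -> first product + released group; partner + first product -> double product + released group; partner + double product -> tris adduct + released group; tris adduct <-> isomer of the product

**Equal steps.** Each substrate takes up partner 3 times on its way to tris adduct, which can then turn into its isomer, so at this charge the partner is the limiting reagent. The readings are of tris adduct, with no reading of the first or double product, so I take equal rate constants as the zero of my scale. I count in turns, one turn being the rate constant times [partner] integrated over time, and after 2 turns 13.5% of the substrate has taken no partner, 27.1% one and 27.1% two. That uses 1.78 equivalents, close to the charge of 1.80 equiv, and puts the equal-step share, the tris adduct plus isomer standing when that much partner is used, at 32.3%. Grey, at 95 °C and 19 mM, reads 9% at 40.0 min, and 5.0 h is 7.50 times that, while green, at 68 °C, reads 3% at 2.50 h, so I judge Sunday's and Saturday's to come near this share and Tuesday's to stay far below it, and I leave the order of the first two open.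

**The forecast.** It names Saturday's and gives 4% (2% to 8%) for Tuesday's, 27% (19% to 34%) for Sunday's and 30% (17% to 40%) for Saturday's, on the ground that “partner runs out, capping tris near 33% if the steps are equal”. Its cap lies close to my share, but I name no leader.

**The result.** Sunday's leads, with tris adduct at 5.01% in Tuesday's, 32.0% in Sunday's and 28.1% in Saturday's.

    substrate + partner → first product + released group (k = 19.5 L mol⁻¹ h⁻¹, Ea = 59.0 kJ mol⁻¹)
    partner + first product → double product + released group (k = 20.6 L mol⁻¹ h⁻¹, Ea = 82.0 kJ mol⁻¹)
    partner + double product → tris adduct + released group (k = 49.6 L mol⁻¹ h⁻¹, Ea = 59.0 kJ mol⁻¹)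
    tris adduct ⇌ isomer of the product (K = 0.660, k = 0.0381 h⁻¹, Ea = 115 kJ mol⁻¹, ΔH = −9.00 kJ mol⁻¹)
    (constants at 80 °C)

**The flasks.** Tris adduct plus isomer, against the equal-step share of 32.3%, reaches 35.3% in Sunday's and 43.2% in Saturday's. At 80 °C, Sunday's temperature, the tris adduct and isomer pair relaxes in 10.4 h, twice the 5.0 h run, and Sunday's ends with isomer to tris adduct at 0.103, whereas Saturday's ends at 0.536 and still holds 28.0% of tris adduct after 50.0 h. The neighbour of Saturday's with 0.450 equiv of partner, left with 0% of it, sits near 0.5 turns, where the equal-step share is 1.44%, and it ends with tris adduct plus isomer at 2.76%.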